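The catalyst was the one charge that differed between Friday's, Sunday's, Tuesday's and Wednesday's flasks, so I looked for one number that would join it to the feed schedule.

| setting | north-east | east | Friday's | Sunday's | Tuesday's | Wednesday's |
|---|---|---|---|---|---|---|
| starting material | 0.020 M (in portions, 3) | 0.020 M (in portions, 3) | 0.020 M (in portions, 3) | 0.020 M (in portions, 3) | 0.020 M (in portions, 3) | 0.020 M (in portions, 3) |
| catalyst | 0.28 mM | 1.2 mM | 0.20 mM | 0.30 mM | 0.50 mM | 0.80 mM |
| remark | run made earlier; portions every 1.0 h | run made earlier; portions every 1.0 h | the portions of starting material follow each other after 1.0 h, the first at the start | the portions of starting material follow each other after 1.0 h, the first at the start | the portions of starting material follow each other after 1.0 h, the first at the start | the portions of starting material follow each other after 1.0 h, the first at the start |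
| time |  |  | 3.0 h | 3.0 h | 3.0 h | 3.0 h |

| run | time / min | target / % |
|---|---|---|
| north-east | 10.0 | 0 |
| north-east | 25.0 | 0 |
| north-east | 50.0 | 0 |
| north-east | 120 | 3.7 |
| east | 15.0 | 0 |
| east | 40.0 | 5.9 |
| east | 80.0 | 7.6 |
| east | 120 | 14.6 |

(each reading ± 1 percentage point)

- the earlier runs were read with a standard deviation of 1 percentage point
- "hardly changes" means that all values lie within two and a half points (for a concentration: within two and a half percent of the largest)

1. amount of target at the end, in percent of the starting material charged for Friday's, Sunday's, Tuesday's, Wednesday's, in this order
2. the shape of the row from first to last (falls all the way / rises, then falls / falls, then rises / rises all the way / hardly changes)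

I wrote the target as made by a pseudo-first-order step in starting material, dy/dt = κ·c·a. Here y is the target as a share of the whole charge, c the catalyst concentration, κ a constant, and a the share of the charge added so far, with nothing taken as lost. Integrated in closed form, this gives y = κ·c·E, where E is the area under a against time. Since a is a third in the first interval, 0.667 in the second and 1.00 in the last, E is 1.00 h at 120 min and 2.00 h at 3.0 h.

The east reading of 14.6 % at 120 min gave me κ = 122 /M/h. I then folded everything into Φ = κ·c·E at the end, the share of the charge standing as target if that rate held. For Friday's flask Φ is 4.87 %. It scales with catalyst, giving 7.30 % for Sunday's, 12.2 % for Tuesday's and 19.5 % for Wednesday's, so I expected a row that rises all the way.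

Was one number enough? Carried to the north-east run at 120 min, the same κ gives 3.41 % against the 3.7 % read, well inside the scatter of 1 percentage point. But in the east run at 40.0 min it gives 3.24 % against 5.9 %, a gap of 2.7 points.

The forecast was 4.8 %, 7.2 %, 11.5 % and 17.5 %, rises all the way, with its yield per mM set "slightly lower at high loading", and its Wednesday's value is lower than my Φ.

Friday's flask gave 4.69 %, and the row went on through 6.86 % and 10.9 % to 16.3 %: rises all the way.

    starting material → side product (k = 0.140 /h)
    starting material + catalyst → catalyst + target (k = 210 /M/h)
    target → over-reaction product (k = 0.340 /h)

Friday's flask stood 0.18 points below its Φ of 4.87 %, and it held 2.18 % of over-reaction product at 3.00 h. Put to Wednesday's flask, Φ of 19.5 % stood 3.2 points above the 16.3 % found, a wider gap than Friday's, and that flask held 7.88 % of over-reaction product at 3.00 h.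

Readings and results are simulated for an exercise; the scatter is artificial.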